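The numbers in the tables stem from a simulated flask with constants of no real substance, and the scatter is random.

The constants worth having here are two, an apparent Michaelis constant K and a limiting rate V, both per starting volume and both read from the zeta and gamma runs at their shared time 2.00 min. With x the share of Zb left, u the share used and c the charge, the integrated rate law reads −K ln x + c u = V t.

all flasks: Zd 4.7 µM

| charge | Zb | Za | remark | time |
|---|---|---|---|---|
| zeta | 28 mM (fed, over 4.0 s) | 5 µM | run made earlier; the fed solution adds 0.10 times the starting volume |  |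
| gamma | 44 mM (fed, over 4.0 s) | 5 µM | run made earlier; the fed solution adds 0.10 times the starting volume |  |
| flask | 20 mM (fed, over 4.0 s) | 5.0 µM | the fed solution adds 0.10 times the starting volume | 3.0 min |

- zeta (time / min: Zc / %, Zb / %): 0.250: 10.7, 88.9; 0.667: 30.2, 69.9; 1.33: 55.0, 44.8; 2.00: 72.3, 27.7; 3.00: 88.8, 11.6; 4.00: 95.3, 4.5
- gamma (time / min: Zc / %, Zb / %): 0.250: 8.1, 92.0; 0.500: 18.3, 82.2; 0.833: 29.4, 70.4; 1.33: 45.5, 55.3; 2.00: 63.6, 36.7; 4.00: 91.6, 8.6

(readings scatter by 0.5 percentage points)

- how much Zc the flask holds at 3.0 min, in percent of the Zb charged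
- how much Zb the flask holds at 3.0 min, in percent of the Zb charged

- amounts are per litre of the starting volume; all of the dose is in the solution fed

K = (Zb used in gamma − Zb used in zeta) / (difference of −ln x) = 27.0 mM

V = 27.5 mM min⁻¹

Both are readings and carry the scatter. Two times follow: the pseudo-first-order time τ = K/V = 0.984 min, and the emptying time D = c/V = 0.728 min, the time this flask's charge takes at the limiting rate. Their ratio is 0.740, and D is shorter than the 3.0 min asked, so saturation enters as a delay on first-order decay. The gradual adding of Zb is passed over.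

−ln x = (t − D u)/τ

Taking u as whole: x = 9.94%

Correcting u: x = 9.23%

This reckoning leaves 9.23% of Zb and 90.8% of Zc. The forecast, on its own fit, says 9.8% of Zb (8.3% to 11.7%) and 90.2% of Zc (88.3% to 91.8%), 0.57 percentage points more Zb than here, judging “Product inhibition or enzyme decay seems slight”.

The flask gives 91.3% of Zc and 8.68% of Zb.

    Zb + Za ⇌ Ze (K = 90.0 M⁻¹, k = 1.40 × 10⁵ M⁻¹ s⁻¹)
    Ze ⇌ Za + Zc (K = 0.970 M, k = 97.0 s⁻¹)
    Za + Zd ⇌ Zf (K = 4.40 × 10⁵ M⁻¹, k = 1.90 × 10⁵ M⁻¹ s⁻¹)

At the end of the feed, 0.0667 min, Ze held 38.7% and Zf 35.5% of the catalyst. Ze then sank to 6.43% at 3.00 min as Zb fell, the making of Zc from Ze reaching its midpoint at 0.933 min, while Zf stood at 45.9%, its backward turnover 99% of the forward one. With D, and with u taken from the flask's own Zb, the rule gives 35.4% of Zb at 1.50 min; the flask holds 34.5%.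

For a neighbour flask, the same charge read at 50 s instead, the same D, starting from 0.5 left, gives in successive passes 62.1%, 56.8% and 59.0% of Zb. The computed neighbour flask holds 58.5% of Zb and 41.5% of Zc.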